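**Plan**
- Enabling feature: in the carbocycle C5–C10, the spiro atom C5 is the only sp3 carbon. It lies para to C8=O, between the arms C6H=C7(OMe) and C10H=C9H. The ring is therefore the retron of a 3-oxidohexatriene closure, and in the opened form the only acidic hydrogen sits on C5.
- Retrosynthetic cuts, in order: the four O–Si bonds; C5–C10 (MeOH returned to C10, giving an open 1,4-dimethoxypenta-1,4-dien-3-one on an oxolane C–H); C6=C7; O2–C3 of the oxolane; C1–C1′ (side chain); C3–C4.
- Forward order: both arenes are bought. The chain C3–C4–C5–C1 is grown from vanillin and joined to the aryloxyacetyl half at C1–C1′. The oxolane closes in step 13 and the carbocycle closes last, in step 20.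
- Stereochemistry: C4 comes from an Evans aldol with the (S)-auxiliary. C1 and C1′ come from an Evans aldol with the (R)-auxiliary. C3 comes from a reversible, trans-selective benzylic cycloetherification. C5 comes from facial control by the oxolane in the ring closure.

Key step: step 20

Assumption: locants follow the 2-oxaspiro[4.5]decane numbering of the target (C1 bears the side chain whose first carbon is C1′, C3 the aryl group, C4 the CH2OH, C5 is the spiro atom); the configuration at the future C5 is erased in step 20, so any epimer at that carbon converges.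

Step 1
Reactants: 1 vanillin
Product: 2 3-methoxy-4-(triisopropylsilyloxy)benzaldehyde
Conditions: TIPSCl, imidazole, DMF, rt
Reagents that add atoms: triisopropylsilyl chloride, CC(C)[Si](Cl)(C(C)C)C(C)C
Why: Silyl ether formation on the phenol; the bulky TIPS group should survive the boron aldol, hydride, enolate and mild acid steps and falls to fluoride at the end.

Step 2
Reactants: 3 (S)-4-benzyl-1,3-oxazolidin-2-one; 4 methyl 4-chloro-4-oxobutanoate
Product: 5 methyl 4-[(4S)-4-benzyl-2-oxo-1,3-oxazolidin-3-yl]-4-oxobutanoate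
Conditions: n-BuLi, THF, −78 °C; then 4
Reagents that add atoms: none
Why: N-Acylation of the lithiated oxazolidinone by the acid chloride, which reacts far faster than the methyl ester.

Step 3
Reactants: 5 succinyl imide; 2 silylated vanillin
Product: 6 methyl (3S,4S)-3-[(4S)-4-benzyl-2-oxo-1,3-oxazolidine-3-carbonyl]-4-hydroxy-4-[3-methoxy-4-(TIPSO)phenyl]butanoate
Conditions: Bu2BOTf, i-Pr2NEt, CH2Cl2, −78 → 0 °C; 2, −78 → 0 °C; pH 7 buffer, MeOH, H2O2
Reagents that add atoms: none
Why: Evans syn-aldol reaction: Bu2BOTf enolises only the imide, and the Z-boron enolate reacts through a chair transition state on the face away from the benzyl group, which sets (3S,4S), that is future C4 and, provisionally, C3.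

Step 4
Reactants: 6 aldol adduct
Product: 8 (4R)-4-{(S)-hydroxy[3-methoxy-4-(TIPSO)phenyl]methyl}oxolan-2-one, via diol ester 7 (not isolated)
Conditions: NaBH4, THF–H2O, 0 °C → rt
Reagents that add atoms: none
Why: Reductive removal of the auxiliary (NaBH4 attacks the activated imide carbonyl, not the ester) is followed by spontaneous lactonisation of the new primary alcohol, which ties future C4–CH2OH and C1 together without touching a stereocentre.

Step 5
Reactants: 8 hydroxy lactone
Product: 9 (4R)-4-{(S)-[3-methoxy-4-(TIPSO)phenyl](triethylsilyloxy)methyl}oxolan-2-one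
Conditions: TESCl, imidazole, CH2Cl2, 0 °C
Reagents that add atoms: triethylsilyl chloride, CC[Si](Cl)(CC)CC
Why: Silyl ether formation; the benzylic TES ether protects the alcohol during enolate chemistry and later serves as the acid-labile leaving group for oxolane closure.

Step 6
Reactants: 9 lactone
Product: 10 (3S,4R)-3-[(benzyloxy)methyl]-4-{(S)-[3-methoxy-4-(TIPSO)phenyl](TESO)methyl}oxolan-2-one
Conditions: LiN(i-Pr)2, THF, −78 °C; BnOCH2Cl, DMPU, −78 → −30 °C
Reagents that add atoms: benzyl chloromethyl ether, ClCOCc1ccccc1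
Why: Lactone enolate alkylation with a protected formaldehyde equivalent; the electrophile should enter trans to the large neighbouring substituent, and this centre (future C5) is erased in step 20 in any case.

Step 7
Reactants: 10 alkylated lactone
Product: 12 (2S,3R,4S)-2-[(benzyloxy)methyl]-3-(TBSOCH2)-N-methoxy-N-methyl-4-[3-methoxy-4-(TIPSO)phenyl]-4-(TESO)butanamide, via hydroxy amide 11 (not isolated)
Conditions: MeNH(OMe)·HCl, i-PrMgCl, THF, −20 → 0 °C; crude product, TBSCl, imidazole, DMF, rt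
Reagents that add atoms: N,O-dimethylhydroxylamine hydrochloride, CNOC.Cl; tert-butyldimethylsilyl chloride, CC(C)(C)[Si](C)(C)Cl
Why: Weinreb aminolysis of the lactone by the chloromagnesium amide, with immediate silylation of the freed primary alcohol to stop relactonisation.

Step 8
Reactants: 12 Weinreb amide
Product: 13 (2S,3R,4S)-2-[(benzyloxy)methyl]-3-(TBSOCH2)-4-[3-methoxy-4-(TIPSO)phenyl]-4-(TESO)butanal
Conditions: i-Bu2AlH, THF, −78 °C
Reagents that add atoms: none
Why: Weinreb amide reduction; the chelated tetrahedral aluminium adduct collapses only on work-up, so the reaction should stop at the aldehyde (future C1).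

Step 9
Reactants: 14 4-(3-hydroxypropyl)-2-methoxyphenol (dihydroconiferyl alcohol)
Product: 15 4-[3-(TBSO)propyl]-2-methoxyphenol
Conditions: TBSCl (1.05 equiv), imidazole, CH2Cl2, 0 °C
Reagents that add atoms: tert-butyldimethylsilyl chloride, CC(C)(C)[Si](C)(C)Cl
Why: Chemoselective silyl ether formation; the primary aliphatic alcohol is more nucleophilic toward TBSCl/imidazole than the hydrogen-bonded guaiacol OH.

Step 10
Reactants: 15 phenol; 16 bromoacetic acid
Product: 17 {4-[3-(TBSO)propyl]-2-methoxyphenoxy}acetic acid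
Conditions: NaH (2.2 equiv), THF–DMF, 0 → 50 °C; dilute HCl to pH 3
Reagents that add atoms: none
Why: Williamson ether synthesis between the sodium phenoxide and sodium bromoacetate; the primary TBS ether tolerates the brief mild acidification.

Step 11
Reactants: 17 aryloxyacetic acid; 18 (R)-4-benzyl-1,3-oxazolidin-2-one
Product: 19 (4R)-4-benzyl-3-({4-[3-(TBSO)propyl]-2-methoxyphenoxy}acetyl)-1,3-oxazolidin-2-one
Conditions: DCC, DMAP (cat.), CH2Cl2, 0 °C → rt
Reagents that add atoms: none
Why: Carbodiimide/DMAP N-acylation of the oxazolidinone by the carboxylic acid.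

Step 12
Reactants: 19 aryloxyacetyl imide; 13 aldehyde
Product: 20 (4R)-4-benzyl-3-[(2R,3S,4S,5R,6S)-2-aryloxy-4-[(benzyloxy)methyl]-3-hydroxy-5-(TBSOCH2)-6-[3-methoxy-4-(TIPSO)phenyl]-6-(TESO)hexanoyl]-1,3-oxazolidin-2-one (aryloxy = 4-[3-(TBSO)propyl]-2-methoxyphenoxy)
Conditions: Bu2BOTf, i-Pr2NEt, CH2Cl2, −78 → 0 °C; 13, −78 → 0 °C; pH 7 buffer, MeOH, H2O2
Reagents that add atoms: none
Why: Evans syn-aldol reaction of an aryloxyacetyl imide, the convergent union of the two halves; the Z-boron enolate and the (R)-auxiliary should override the aldehyde bias and set C1 (S) and C1′ with the syn (threo) relation of the target.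

Step 13
Reactants: 20 aldol adduct
Product: 21 (4R)-4-benzyl-3-[(2R)-2-{(2S,3S,4R,5S)-3-[(benzyloxy)methyl]-4-(TBSOCH2)-5-[3-methoxy-4-(TIPSO)phenyl]oxolan-2-yl}-2-{4-[3-(TBSO)propyl]-2-methoxyphenoxy}acetyl]-1,3-oxazolidin-2-one
Conditions: p-TsOH·H2O (10 mol %), CH2Cl2, 0 °C → rt
Reagents that add atoms: none
Why: Acid-catalysed SN1 cycloetherification to the five-membered ring; ionisation of the electron-rich benzylic TES ether and capture by the C1 hydroxyl, reversible under the conditions, should place the aryl group trans to the C4 CH2OTBS group (3S).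

Step 14
Reactants: 21 oxolane imide
Product: 22 (2S)-2-{(2S,3S,4R,5S)-3-[(benzyloxy)methyl]-4-(TBSOCH2)-5-[3-methoxy-4-(TIPSO)phenyl]oxolan-2-yl}-2-{4-[3-(TBSO)propyl]-2-methoxyphenoxy}ethanol
Conditions: LiBH4, MeOH (1 equiv), Et2O–THF, 0 °C
Reagents that add atoms: none
Why: Reductive cleavage of the N-acyloxazolidinone to the primary alcohol; no stereocentre is affected (the descriptor at C1′ changes only by priority).

Step 15
Reactants: 22 primary alcohol
Product: 23 TBS ether of 22 (side chain CH(OAr)CH2OTBS)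
Conditions: TBSCl, imidazole, DMF, rt
Reagents that add atoms: tert-butyldimethylsilyl chloride, CC(C)(C)[Si](C)(C)Cl
Why: Silyl ether formation, so that all hydroxyl groups to be freed at the end carry fluoride-labile groups.

Step 16
Reactants: 23 benzyl ether
Product: 24 {(2S,3S,4R,5S)-2-[(1S)-1-aryloxy-2-(TBSO)ethyl]-4-(TBSOCH2)-5-[3-methoxy-4-(TIPSO)phenyl]oxolan-3-yl}methanol
Conditions: H2 (1 atm), Pd/C, EtOAc, rt, monitored closely
Reagents that add atoms: none
Why: Catalytic hydrogenolysis; the unhindered primary benzyl ether should cleave well before the hindered cyclic 2-aryl ether.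

Step 17
Reactants: 24 primary alcohol
Product: 25 (2S,3R,4R,5S)-2-[(1S)-1-aryloxy-2-(TBSO)ethyl]-4-(TBSOCH2)-5-[3-methoxy-4-(TIPSO)phenyl]oxolane-3-carbaldehyde
Conditions: Dess–Martin periodinane, CH2Cl2, 0 °C → rt
Reagents that add atoms: none
Why: Dess–Martin oxidation under near-neutral conditions gives the aldehyde (future C6) without affecting silyl or aryl ethers.

Step 18
Reactants: 26 diethyl (methoxymethyl)phosphonate; 27 methyl (E)-3-methoxyacrylate
Product: 28 diethyl [(3E)-1,4-dimethoxy-2-oxobut-3-en-1-yl]phosphonate (racemic)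
Conditions: LiN(i-Pr)2 (2.1 equiv), THF, −78 °C; 27, −78 → −20 °C
Reagents that add atoms: none
Why: Acylation of the α-lithiated phosphonate by the ester (1,2-attack on a vinylogous carbonate); the second equivalent of base stores the product as its enolate and prevents over-addition.

Step 19
Reactants: 25 aldehyde; 28 ketophosphonate
Product: 29 (1E,4Z)-1,4-dimethoxy-5-{(2S,3S,4R,5S)-2-[(1S)-1-aryloxy-2-(TBSO)ethyl]-4-(TBSOCH2)-5-[3-methoxy-4-(TIPSO)phenyl]oxolan-3-yl}penta-1,4-dien-3-one
Conditions: LiCl, DBU, MeCN, 0 °C → rt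
Reagents that add atoms: none
Why: Horner–Wadsworth–Emmons olefination under Masamune–Roush conditions; the Z enol ether (acyl group trans to the oxolane) is expected, but this geometry and the adjacent centre are both erased in step 20.

Step 20
Reactants: 29 open dienone
Product: 32 (1S,3S,4R,5S)-1-[(1S)-1-aryloxy-2-(TBSO)ethyl]-4-(TBSOCH2)-7-methoxy-3-[3-methoxy-4-(TIPSO)phenyl]-2-oxaspiro[4.5]deca-6,9-dien-8-one, via lithium trienolate 30 (not isolated), via lithium methoxycyclohexadienolate 31 (not isolated)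
Conditions: LiN(SiMe3)2 (1.5 equiv), THF, −78 °C → rt (→ 40 °C if needed)
Reagents that add atoms: none
Why: Proposed new method: LiN(SiMe3)2 removes the only acidic hydrogen of 29, the γ-H on the future C5, to give the cross-conjugated trienolate 30, a 3-oxidohexatriene (C5=C6–C7(OMe)=C8(OLi)–C9=C10–OMe) in which lithium bridging the oxide and the C7 methoxy group holds C6 and C9 cis, so that the termini C5 and C10 face each other. A thermally allowed disrotatory 6π electrocyclisation (formally a 6-endo-trig vinylogous addition) closes the carbocycle through the C5–C10 bond to dienolate 31, and E1cB loss of LiOMe from C10 makes the closure irreversible and delivers the dienone oxidation level directly. The closest known reaction types are the oxyanion-accelerated electrocyclisation of 3-oxidohexatrienes formed when alkenyllithiums add to cyclobutenones (two-carbon ring expansion to cyclohexenones) and the base-induced closure of phorone to isophorone; new here are the γ-deprotonative entry, the fully substituted ring terminus and the alkoxide-expelling terminus. The only new stereocentre, C5, is controlled by the oxolane: allylic strain with the exocyclic C5=C6 bond pushes the C1 side chain and the C4 CH2OTBS group, both on one face, into pseudoaxial positions, so C10 should bond on the opposite face, which places C10 anti and the methoxy-bearing C6 syn to them, as in the target (5S). The step needs γ-deprotonation without amide addition (hindered base, vinylogous-ester acceptor), attack through C5 rather than C7 (C7 would give a four-membered ring) and survival of the ring oxygen β to C5 (its expulsion would be a retro-5-endo-trig process with poor orbital overlap). Acid is excluded throughout because 29 is also a polarised Nazarov substrate.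

Step 21
Reactants: 32 protected spirodienone
Product: 33 CNP0252711.1, (1S,3S,4R,5S)-1-{(1S)-2-hydroxy-1-[4-(3-hydroxypropyl)-2-methoxyphenoxy]ethyl}-3-(4-hydroxy-3-methoxyphenyl)-4-(hydroxymethyl)-7-methoxy-2-oxaspiro[4.5]deca-6,9-dien-8-one
Conditions: Bu4NF, AcOH (1:1), THF, 0 °C → rt
Reagents that add atoms: none
Why: Fluoride-mediated global desilylation buffered with AcOH, which should avoid both acid-induced fragmentation of the spirodienone and base-induced oxa-Michael addition of the freed alcohols.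

**Compound list**
1 | vanillin | O=Cc1ccc(O)c(OC)c1 | starting material
2 | 3-methoxy-4-(triisopropylsilyloxy)benzaldehyde | O=Cc1ccc(O[Si](C(C)C)(C(C)C)C(C)C)c(OC)c1 | intermediate
3 | (S)-4-benzyl-1,3-oxazolidin-2-one | O=C1N[C@@H](Cc2ccccc2)CO1 | starting material
4 | methyl 4-chloro-4-oxobutanoate | COC(=O)CCC(=O)Cl | starting material
5 | succinyl imide | COC(=O)CCC(=O)N1[C@@H](Cc2ccccc2)COC1=O | intermediate
6 | first syn-aldol adduct | COC(=O)C[C@H](C(=O)N1[C@@H](Cc2ccccc2)COC1=O)[C@H](O)c1ccc(O[Si](C(C)C)(C(C)C)C(C)C)c(OC)c1 | intermediate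
7 | diol ester, methyl (3R,4S)-4-hydroxy-3-(hydroxymethyl)-4-arylbutanoate (not isolated) | COC(=O)C[C@H](CO)[C@H](O)c1ccc(O[Si](C(C)C)(C(C)C)C(C)C)c(OC)c1 | intermediate
8 | hydroxy lactone | O=C1C[C@H](CO1)[C@H](O)c1ccc(O[Si](C(C)C)(C(C)C)C(C)C)c(OC)c1 | intermediate
9 | TES-protected lactone | O=C1C[C@H](CO1)[C@H](O[Si](CC)(CC)CC)c1ccc(O[Si](C(C)C)(C(C)C)C(C)C)c(OC)c1 | intermediate
10 | α-(benzyloxymethyl) lactone | O=C1[C@H](COCc2ccccc2)[C@H](CO1)[C@H](O[Si](CC)(CC)CC)c1ccc(O[Si](C(C)C)(C(C)C)C(C)C)c(OC)c1 | intermediate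
11 | hydroxy Weinreb amide (not isolated) | CON(C)C(=O)[C@H](COCc1ccccc1)[C@H](CO)[C@H](O[Si](CC)(CC)CC)c1ccc(O[Si](C(C)C)(C(C)C)C(C)C)c(OC)c1 | intermediate
12 | silylated Weinreb amide | CON(C)C(=O)[C@H](COCc1ccccc1)[C@H](CO[Si](C)(C)C(C)(C)C)[C@H](O[Si](CC)(CC)CC)c1ccc(O[Si](C(C)C)(C(C)C)C(C)C)c(OC)c1 | intermediate
13 | open-chain aldehyde | O=C[C@H](COCc1ccccc1)[C@H](CO[Si](C)(C)C(C)(C)C)[C@H](O[Si](CC)(CC)CC)c1ccc(O[Si](C(C)C)(C(C)C)C(C)C)c(OC)c1 | intermediate
14 | dihydroconiferyl alcohol | COc1cc(CCCO)ccc1O | starting material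
15 | 4-[3-(TBSO)propyl]-2-methoxyphenol | COc1cc(CCCO[Si](C)(C)C(C)(C)C)ccc1O | intermediate
16 | bromoacetic acid | OC(=O)CBr | starting material
17 | aryloxyacetic acid | COc1cc(CCCO[Si](C)(C)C(C)(C)C)ccc1OCC(O)=O | intermediate
18 | (R)-4-benzyl-1,3-oxazolidin-2-one | O=C1N[C@H](Cc2ccccc2)CO1 | starting material
19 | aryloxyacetyl imide | COc1cc(CCCO[Si](C)(C)C(C)(C)C)ccc1OCC(=O)N1[C@H](Cc2ccccc2)COC1=O | intermediate
20 | second syn-aldol adduct | C(OCc1ccccc1)[C@@H]([C@H](O)[C@@H](Oc1ccc(CCCO[Si](C)(C)C(C)(C)C)cc1OC)C(=O)N1[C@H](Cc2ccccc2)COC1=O)[C@H](CO[Si](C)(C)C(C)(C)C)[C@H](O[Si](CC)(CC)CC)c1ccc(O[Si](C(C)C)(C(C)C)C(C)C)c(OC)c1 | intermediate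
21 | oxolane imide | C(OCc2ccccc2)[C@@H]1[C@H](CO[Si](C)(C)C(C)(C)C)[C@@H](c2ccc(O[Si](C(C)C)(C(C)C)C(C)C)c(OC)c2)O[C@@H]1[C@H](C(=O)N1[C@H](Cc2ccccc2)COC1=O)Oc1ccc(CCCO[Si](C)(C)C(C)(C)C)cc1OC | intermediate
22 | oxolane side-chain alcohol | C(OCc2ccccc2)[C@@H]1[C@H](CO[Si](C)(C)C(C)(C)C)[C@@H](c2ccc(O[Si](C(C)C)(C(C)C)C(C)C)c(OC)c2)O[C@@H]1[C@H](CO)Oc1ccc(CCCO[Si](C)(C)C(C)(C)C)cc1OC | intermediate
23 | fully protected oxolane benzyl ether | C(OCc2ccccc2)[C@@H]1[C@H](CO[Si](C)(C)C(C)(C)C)[C@@H](c2ccc(O[Si](C(C)C)(C(C)C)C(C)C)c(OC)c2)O[C@@H]1[C@H](CO[Si](C)(C)C(C)(C)C)Oc1ccc(CCCO[Si](C)(C)C(C)(C)C)cc1OC | intermediate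
24 | oxolan-3-ylmethanol | OC[C@@H]1[C@H](CO[Si](C)(C)C(C)(C)C)[C@@H](c2ccc(O[Si](C(C)C)(C(C)C)C(C)C)c(OC)c2)O[C@@H]1[C@H](CO[Si](C)(C)C(C)(C)C)Oc1ccc(CCCO[Si](C)(C)C(C)(C)C)cc1OC | intermediate
25 | oxolane-3-carbaldehyde | O=C[C@@H]1[C@H](CO[Si](C)(C)C(C)(C)C)[C@@H](c2ccc(O[Si](C(C)C)(C(C)C)C(C)C)c(OC)c2)O[C@@H]1[C@H](CO[Si](C)(C)C(C)(C)C)Oc1ccc(CCCO[Si](C)(C)C(C)(C)C)cc1OC | intermediate
26 | diethyl (methoxymethyl)phosphonate | CCOP(=O)(COC)OCC | starting material
27 | methyl (E)-3-methoxyacrylate | CO/C=C/C(=O)OC | starting material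
28 | diethyl [(3E)-1,4-dimethoxy-2-oxobut-3-en-1-yl]phosphonate | CCOP(=O)(OCC)C(OC)C(=O)/C=C/OC | intermediate
29 | open cross-conjugated dienone | CO/C=C/C(=O)/C(OC)=C/[C@@H]1[C@H](CO[Si](C)(C)C(C)(C)C)[C@@H](c2ccc(O[Si](C(C)C)(C(C)C)C(C)C)c(OC)c2)O[C@@H]1[C@H](CO[Si](C)(C)C(C)(C)C)Oc1ccc(CCCO[Si](C)(C)C(C)(C)C)cc1OC | intermediate
30 | lithium trienolate (3-oxidohexatriene, not isolated) | [Li+].CO/C=C/C([O-])=C(OC)\C=C1[C@H](CO[Si](C)(C)C(C)(C)C)[C@@H](c2ccc(O[Si](C(C)C)(C(C)C)C(C)C)c(OC)c2)O[C@@H]1[C@H](CO[Si](C)(C)C(C)(C)C)Oc1ccc(CCCO[Si](C)(C)C(C)(C)C)cc1OC | intermediate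
31 | lithium 10-methoxycyclohexadienolate (C10 configuration irrelevant, not isolated) | [Li+].COC1=C[C@]2(C(OC)C=C1[O-])[C@H](CO[Si](C)(C)C(C)(C)C)[C@@H](c1ccc(O[Si](C(C)C)(C(C)C)C(C)C)c(OC)c1)O[C@@H]2[C@H](CO[Si](C)(C)C(C)(C)C)Oc1ccc(CCCO[Si](C)(C)C(C)(C)C)cc1OC | intermediate
32 | protected spirodienone | COC1=C[C@]2(C=CC1=O)[C@H](CO[Si](C)(C)C(C)(C)C)[C@@H](c1ccc(O[Si](C(C)C)(C(C)C)C(C)C)c(OC)c1)O[C@@H]2[C@H](CO[Si](C)(C)C(C)(C)C)Oc1ccc(CCCO[Si](C)(C)C(C)(C)C)cc1OC | intermediate
33 | CNP0252711.1 | COC1=C[C@]2(C=CC1=O)[C@H](CO)[C@@H](c1ccc(O)c(OC)c1)O[C@@H]2[C@H](CO)Oc1ccc(CCCO)cc1OC | target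

**Totals**
Total step count: 21.
Longest linear sequence: 16 steps (steps 1, 3–8, 12–17, 19–21).

**Steps most likely to fail**

1. Step 20.
- What may go wrong: the trienolate may close too slowly. Reprotonation to deconjugated isomers, amide addition to the methoxyvinyl ketone, or erosion of facial control on heating would then take over.
- Fallback (Robinson annulation): it builds the same ring, sets out from aldehyde 25 and returns at 32.
  - DBU-catalysed Michael addition of 25, through its enolate, to 1-methoxybut-3-en-2-one, again on the face anti to the two flanking groups, should give the quaternary keto aldehyde F1.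
  - Intramolecular aldol condensation (piperidinium acetate, toluene, heat), in which only the CH2OMe carbon can reach the aldehyde through a six-membered ring, should give the spiro 2-methoxycyclohexenone F2.
  - LiN(SiMe3)2/Me3SiCl should give the trimethylsilyl dienol ether F3.
  - Saegusa–Ito dehydrogenation with Pd(OAc)2 in MeCN should give 32.

2. Step 19.
- What may go wrong: the α-methoxy ketophosphonate anion is a weak, bulky nucleophile, so the olefination may stall at the hindered aldehyde while enolisation and epimerisation consume it.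
- Fallback (stepwise chain growth): it sets out from 25 and returns at 29.
  - Horner–Wadsworth–Emmons reaction with the smaller anion of methyl 2-(dimethoxyphosphoryl)-2-methoxyacetate (NaH, THF) should give the methyl 2-methoxyacrylate F4.
  - MeNH(OMe)·HCl/i-PrMgCl should give the Weinreb amide F5.
  - (E)-2-Methoxyvinyllithium, made from (E)-tributyl(2-methoxyvinyl)stannane and n-BuLi, should add once to give 29.

3. Step 13.
- What may go wrong: after ionisation, the benzylic cation may be captured by the benzyl ether oxygen or lose a proton, or the primary silyl ethers may be lost under the acid.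
- Fallback (closure at the ketone oxidation level): it sets out from 20 and returns at 21.
  - Selective TES removal (PPTS, EtOH) should give the diol F6.
  - MnO2 should oxidise only the benzylic alcohol, and the aryl ketone should close on the C1 hydroxyl to the cyclic hemiketal F7.
  - Reductive etherification with Et3SiH/BF3·OEt2 (−78 → −20 °C, warmed so that the 2-aryl centre equilibrates to the trans isomer) should give 21.

**Further compounds**
F1 | step 20 | quaternary keto aldehyde | O=C[C@]1(CCC(=O)COC)[C@H](CO[Si](C)(C)C(C)(C)C)[C@@H](c2ccc(O[Si](C(C)C)(C(C)C)C(C)C)c(OC)c2)O[C@@H]1[C@H](CO[Si](C)(C)C(C)(C)C)Oc1ccc(CCCO[Si](C)(C)C(C)(C)C)cc1OC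
F2 | step 20 | spiro 2-methoxycyclohexenone | COC1=C[C@]2(CCC1=O)[C@H](CO[Si](C)(C)C(C)(C)C)[C@@H](c1ccc(O[Si](C(C)C)(C(C)C)C(C)C)c(OC)c1)O[C@@H]2[C@H](CO[Si](C)(C)C(C)(C)C)Oc1ccc(CCCO[Si](C)(C)C(C)(C)C)cc1OC
F3 | step 20 | trimethylsilyl dienol ether | COC1=C[C@]2(CC=C1O[Si](C)(C)C)[C@H](CO[Si](C)(C)C(C)(C)C)[C@@H](c1ccc(O[Si](C(C)C)(C(C)C)C(C)C)c(OC)c1)O[C@@H]2[C@H](CO[Si](C)(C)C(C)(C)C)Oc1ccc(CCCO[Si](C)(C)C(C)(C)C)cc1OC
F4 | step 19 | methyl 2-methoxyacrylate | COC(=O)/C(OC)=C/[C@@H]1[C@H](CO[Si](C)(C)C(C)(C)C)[C@@H](c2ccc(O[Si](C(C)C)(C(C)C)C(C)C)c(OC)c2)O[C@@H]1[C@H](CO[Si](C)(C)C(C)(C)C)Oc1ccc(CCCO[Si](C)(C)C(C)(C)C)cc1OC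
F5 | step 19 | Weinreb amide | CON(C)C(=O)/C(OC)=C/[C@@H]1[C@H](CO[Si](C)(C)C(C)(C)C)[C@@H](c2ccc(O[Si](C(C)C)(C(C)C)C(C)C)c(OC)c2)O[C@@H]1[C@H](CO[Si](C)(C)C(C)(C)C)Oc1ccc(CCCO[Si](C)(C)C(C)(C)C)cc1OC
F6 | step 13 | diol | C(OCc1ccccc1)[C@@H]([C@H](O)[C@@H](Oc1ccc(CCCO[Si](C)(C)C(C)(C)C)cc1OC)C(=O)N1[C@H](Cc2ccccc2)COC1=O)[C@H](CO[Si](C)(C)C(C)(C)C)[C@H](O)c1ccc(O[Si](C(C)C)(C(C)C)C(C)C)c(OC)c1
F7 | step 13 | cyclic hemiketal | C(OCc2ccccc2)[C@@H]1[C@H](CO[Si](C)(C)C(C)(C)C)C(O)(c2ccc(O[Si](C(C)C)(C(C)C)C(C)C)c(OC)c2)O[C@@H]1[C@H](C(=O)N1[C@H](Cc2ccccc2)COC1=O)Oc1ccc(CCCO[Si](C)(C)C(C)(C)C)cc1OC
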